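Retrosynthesis (ring locants O1, C2–C5; C1′ is the exocyclic C–Br carbon): the O1–C2 and C3–Br bonds are cut together (5-endo bromoetherification), then C1′–Br (oxirane opening), C–Cl and the oxirane, and last the C5–C1′ bond itself, cut as a C=C (Wittig) into a seven-carbon bromodienal and a three-carbon ylide.
Enabling feature: O1 on C5 and Br on C1′ are vicinal and anti, the print of an anti O/Br addition across an (E)-trisubstituted olefin lying exactly on C5–C1′; the same O/Br pair (O1–C2, C3–Br) inside the oxolane ring marks the second olefin.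
Forward: bromodienal and ylide are joined to the acyclic C10 chain as an (E,E,E)-triene; oxirane, chloride and tertiary bromide follow; the oxolane ring is closed last through its O1–C2 bond.
Stereochemistry: olefin geometries from stabilised-ylide Wittig and Takai reactions; absolute configuration from one Sharpless epoxidation (D-(−)-DET); C1′ by inversion in the bromide opening; C2 and C3 are relayed from C5 in the anti, 5-endo ring closure.

Key step: step 4

Step 1
Reactants: 1 3-[(tert-butyldimethylsilyl)oxy]propanal; 2 2-(triphenyl-λ5-phosphanylidene)propanal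
Product: 3 (2E)-5-[(tert-butyldimethylsilyl)oxy]-2-methylpent-2-enal
Conditions: toluene, 90 °C
Reagents that add atoms: none
Why: Wittig olefination with a formyl-stabilised ylide, whose reversible addition and late transition state give the (E)-trisubstituted enal (CHO trans to the chain); the β-silyloxy aldehyde is tolerated because the ylide is only weakly basic.

Step 2
Reactants: 3 (2E)-5-[(tert-butyldimethylsilyl)oxy]-2-methylpent-2-enal
Product: 4 tert-butyl{[(3E,5E)-6-bromo-4-methylhexa-3,5-dien-1-yl]oxy}dimethylsilane
Conditions: CrBr3, LiAlH4, THF, 0 °C → rt; then 3, CHBr3, 50 °C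
Reagents that add atoms: bromoform, BrC(Br)Br
Why: Takai–Utimoto haloolefination, in which the gem-dichromium species from CHBr3 and Cr(II) adds 1,2 to the enal and anti-eliminates to the (E)-vinyl bromide, CrBr2 being used instead of CrCl2 so that no chloride is exchanged into the product.

Step 3
Reactants: 4 tert-butyl{[(3E,5E)-6-bromo-4-methylhexa-3,5-dien-1-yl]oxy}dimethylsilane
Product: 5 (3E,5E)-6-bromo-4-methylhexa-3,5-dien-1-ol
Conditions: CSA (cat.), MeOH, 0 °C → rt
Reagents that add atoms: none
Why: Acid-catalysed methanolysis of a primary tert-butyldimethylsilyl ether, to which the bromodiene is inert.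

Step 4
Reactants: 5 (3E,5E)-6-bromo-4-methylhexa-3,5-dien-1-ol; 6 ethyl 2-(triphenyl-λ5-phosphanylidene)propanoate
Product: 8 ethyl (2E,5E,7E)-8-bromo-2,6-dimethylocta-2,5,7-trienoate, via dienal 7 (not isolated)
Conditions: IBX, 6, DMSO, rt
Reagents that add atoms: none
Why: IBX oxidises the homoallylic alcohol to the β,γ-unsaturated aldehyde 7, which is trapped as it forms by the ester-stabilised ylide 6 through [2+2] addition to an oxaphosphetane and syn-elimination of Ph3PO. The closest known reaction type is the one-pot IBX (or Dess–Martin)/stabilised-ylide olefination used for aldehydes that cannot be stored. No ring is closed and no stereocentre is made; the new stereo-element is the C2=C3 olefin, whose (E) geometry follows from the reversible addition and late, dipole-minimised transition state of an α-methyl ester ylide. The step needs E/Z selectivity and positional integrity of the skipped diene: the first is secured by the α-branched stabilised ylide, the second by keeping 7 at a low stationary concentration under near-neutral conditions, so that it is olefinated before its C3=C4 bond can move into conjugation. This (E) geometry is the stored information of the route: it is what later places O1 on C5 and Br on C1′ anti across the bond formed here.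

Step 5
Reactants: 8 ethyl (2E,5E,7E)-8-bromo-2,6-dimethylocta-2,5,7-trienoate
Product: 9 (2E,5E,7E)-8-bromo-2,6-dimethylocta-2,5,7-trien-1-ol
Conditions: DIBAL-H, CH2Cl2, −78 °C
Reagents that add atoms: none
Why: DIBAL-H reduction of an α,β-unsaturated ester to the allylic alcohol (1,2-reduction at −78 °C), which touches neither the vinyl bromide nor the olefin geometries.

Step 6
Reactants: 9 (2E,5E,7E)-8-bromo-2,6-dimethylocta-2,5,7-trien-1-ol
Product: 10 [(2R,3R)-3-[(2E,4E)-5-bromo-3-methylpenta-2,4-dien-1-yl]-2-methyloxiran-2-yl]methanol
Conditions: Ti(OiPr)4 (cat.), D-(−)-DET (cat.), TBHP, 4 Å MS, CH2Cl2, −20 °C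
Reagents that add atoms: tert-butyl hydroperoxide, CC(C)(C)OO
Why: Sharpless asymmetric epoxidation, in which only the allylic-alcohol olefin is bound to titanium and D-(−)-DET directs oxygen to the face giving the (2R,3R)-epoxy alcohol (mirror image of the (2S,3S) products that (E)-allylic alcohols give with L-(+)-DET), so that both oxirane stereocentres follow from the catalyst and the (E) geometry.

Step 7
Reactants: 10 [(2R,3R)-3-[(2E,4E)-5-bromo-3-methylpenta-2,4-dien-1-yl]-2-methyloxiran-2-yl]methanol
Product: 11 (2S,3R)-3-[(2E,4E)-5-bromo-3-methylpenta-2,4-dien-1-yl]-2-(chloromethyl)-2-methyloxirane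
Conditions: PPh3, CCl4, NaHCO3 (trace), reflux
Reagents that add atoms: carbon tetrachloride, ClC(Cl)(Cl)Cl
Why: Appel chlorination, an SN2 displacement of the alkoxyphosphonium group by chloride at the primary carbon under neutral conditions that leaves the oxirane and both stereocentres untouched (the descriptor at C2 changes to S only because CH2Cl now outranks the ring carbon).

Step 8
Reactants: 11 (2S,3R)-3-[(2E,4E)-5-bromo-3-methylpenta-2,4-dien-1-yl]-2-(chloromethyl)-2-methyloxirane
Product: 12 (2R,3R,5E,7E)-2,8-dibromo-1-chloro-2,6-dimethylocta-5,7-dien-3-ol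
Conditions: 48% aq. HBr, THF, 0 °C
Reagents that add atoms: hydrogen bromide, Br
Why: Acid-promoted ring opening of a trisubstituted oxirane by bromide (halohydrin formation), which occurs anti at the tertiary carbon that carries most of the positive charge, as in acid-catalysed openings of related 2-methyl-2,3-epoxy alcohols, and so sets the tertiary C–Br centre (2R) by inversion while the carbinol centre (3R) keeps its C–O bond.

Step 9
Reactants: 12 (2R,3R,5E,7E)-2,8-dibromo-1-chloro-2,6-dimethylocta-5,7-dien-3-ol
Product: 13 (2S,3R,5R)-3-bromo-5-[(2R)-2-bromo-1-chloropropan-2-yl]-2-[(E)-2-bromoethenyl]-2-methyloxolane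
Conditions: NBS, MeCN, −20 → 0 °C
Reagents that add atoms: N-bromosuccinimide, O=C1CCC(=O)N1Br
Why: 5-endo-trig bromoetherification of a homoallylic alcohol, in which Br+ adds to C5 of the diene and the C3 hydroxyl closes anti on the tertiary allylic carbon C6, so that the (E) geometry places Br cis to the ring methyl group (ring C2 S, ring C3 R) and the envelope transition state with the bulky C(Br)(CH3)CH2Cl group pseudo-equatorial places Br cis to that group, the sense established for halocyclisations of (E)- and (Z)-homoallylic alcohols (3-halogen cis to the 5-substituent).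

Compound list
1 | 3-[(tert-butyldimethylsilyl)oxy]propanal | O=CCCO[Si](C)(C)C(C)(C)C | starting material
2 | 2-(triphenyl-λ5-phosphanylidene)propanal | CC(C=O)=P(c1ccccc1)(c1ccccc1)c1ccccc1 | starting material
3 | (2E)-5-[(tert-butyldimethylsilyl)oxy]-2-methylpent-2-enal | O=C/C(C)=C/CCO[Si](C)(C)C(C)(C)C | intermediate
4 | tert-butyl{[(3E,5E)-6-bromo-4-methylhexa-3,5-dien-1-yl]oxy}dimethylsilane | Br/C=C/C(C)=C/CCO[Si](C)(C)C(C)(C)C | intermediate
5 | (3E,5E)-6-bromo-4-methylhexa-3,5-dien-1-ol | Br/C=C/C(C)=C/CCO | intermediate
6 | ethyl 2-(triphenyl-λ5-phosphanylidene)propanoate | CCOC(=O)C(C)=P(c1ccccc1)(c1ccccc1)c1ccccc1 | starting material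
7 | (3E,5E)-6-bromo-4-methylhexa-3,5-dienal | Br/C=C/C(C)=C/CC=O | intermediate (not isolated)
8 | ethyl (2E,5E,7E)-8-bromo-2,6-dimethylocta-2,5,7-trienoate | Br/C=C/C(C)=C/C/C=C(\C)C(=O)OCC | intermediate
9 | (2E,5E,7E)-8-bromo-2,6-dimethylocta-2,5,7-trien-1-ol | Br/C=C/C(C)=C/C/C=C(\C)CO | intermediate
10 | [(2R,3R)-3-[(2E,4E)-5-bromo-3-methylpenta-2,4-dien-1-yl]-2-methyloxiran-2-yl]methanol | C[C@]1(CO)O[C@@H]1C/C=C(C)/C=C/Br | intermediate
11 | (2S,3R)-3-[(2E,4E)-5-bromo-3-methylpenta-2,4-dien-1-yl]-2-(chloromethyl)-2-methyloxirane | C[C@]1(CCl)O[C@@H]1C/C=C(C)/C=C/Br | intermediate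
12 | (2R,3R,5E,7E)-2,8-dibromo-1-chloro-2,6-dimethylocta-5,7-dien-3-ol | C[C@](Br)(CCl)[C@H](O)C/C=C(C)/C=C/Br | intermediate
13 | (2S,3R,5R)-3-bromo-5-[(2R)-2-bromo-1-chloropropan-2-yl]-2-[(E)-2-bromoethenyl]-2-methyloxolane | C[C@](Br)(CCl)[C@H]1C[C@@H](Br)[C@](C)(/C=C/Br)O1 | target

Total step count: 9. Longest linear sequence: 9 steps (1 → 13).

Steps most likely to fail

Step 4. What may go wrong: migration of the C3=C4 double bond of aldehyde 7 into conjugation, or its self-condensation, faster than the olefination. The fallback sets out from 6 and comes back at 8. The C2=C3 olefin is still made from ylide 6, but with a robust aldehyde, and the two halves are joined instead at the doubly allylic CH2 by sp2–sp3 coupling. Wittig reaction of 6 with chloroacetaldehyde should give ethyl (2E)-4-chloro-2-methylbut-2-enoate F1. Pd(0)-catalysed Negishi-type coupling of F1 with the (E)-alkenylalane from Zr-catalysed carboalumination (Me3Al, Cp2ZrCl2 cat.) of tert-butyldimethyl(prop-2-yn-1-yloxy)silane should give ethyl (2E,5E)-7-[(tert-butyldimethylsilyl)oxy]-2,6-dimethylhepta-2,5-dienoate F2. CSA/MeOH should then give ethyl (2E,5E)-7-hydroxy-2,6-dimethylhepta-2,5-dienoate F3, MnO2 the enal ethyl (2E,5E)-2,6-dimethyl-7-oxohepta-2,5-dienoate F4, and Takai bromo-olefination (CHBr3, CrBr2) of F4 returns 8.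

Step 8. What may go wrong: bromide attack at the secondary oxirane carbon (the CH2Cl group lowers the cationic character of the tertiary carbon), HBr addition to the bromodiene, or re-closure of the bromohydrin to the oxirane on handling. The fallback sets out from 11 and comes back at 13, so it also replaces step 9. With Br2 (1 equiv, CH2Cl2, −78 °C) the bromonium ion formed at the diene should be captured 5-endo by the oxirane oxygen, giving 3-bromo-2-[(E)-2-bromoethenyl]-6-(chloromethyl)-2,6-dimethyl-1-oxoniabicyclo[3.1.0]hexane bromide F5 (not isolated, configuration as in its SMILES). Its strained bond from oxygen to the tertiary carbon should then be opened exo by bromide with inversion. This is the halonium-triggered epoxide participation with halide capture known from transannular and acyclic cases. The facial selectivity of this closure is not covered by the homoallylic-alcohol precedent of step 9 and would have to be established.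

Step 2. What may go wrong: incomplete E selectivity, halogen exchange or reduction during the chromium-mediated olefination of the α-branched enal. The fallback sets out from 3 and comes back at 4. Colvin rearrangement with lithiated trimethylsilyldiazomethane (THF, −78 °C → rt) should give tert-butyl{[(3E)-4-methylhex-3-en-5-yn-1-yl]oxy}dimethylsilane F6. Hydrozirconation (Cp2Zr(H)Cl) and bromination of the (E)-alkenylzirconocene with NBS, with retention, returns 4.

Further compounds
F1 | step 4 | ethyl (2E)-4-chloro-2-methylbut-2-enoate | CCOC(=O)/C(C)=C/CCl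
F2 | step 4 | ethyl (2E,5E)-7-[(tert-butyldimethylsilyl)oxy]-2,6-dimethylhepta-2,5-dienoate | CCOC(=O)/C(C)=C/C/C=C(\C)CO[Si](C)(C)C(C)(C)C
F3 | step 4 | ethyl (2E,5E)-7-hydroxy-2,6-dimethylhepta-2,5-dienoate | CCOC(=O)/C(C)=C/C/C=C(\C)CO
F4 | step 4 | ethyl (2E,5E)-2,6-dimethyl-7-oxohepta-2,5-dienoate | CCOC(=O)/C(C)=C/C/C=C(\C)C=O
F5 | step 8 | 3-bromo-2-[(E)-2-bromoethenyl]-6-(chloromethyl)-2,6-dimethyl-1-oxoniabicyclo[3.1.0]hexane bromide | C[C@@]1(CCl)[C@H]2C[C@@H](Br)[C@](C)(/C=C/Br)[O+]12.[Br-]
F6 | step 2 | tert-butyl{[(3E)-4-methylhex-3-en-5-yn-1-yl]oxy}dimethylsilane | C#C/C(C)=C/CCO[Si](C)(C)C(C)(C)C
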